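The seven-membered ring is opened at two bonds: C5–C6 (carbinol carbon to the adjacent CHMe) and C9a–C9 (trimethoxyarene to the spiro carbon). The two halves are first joined through the future acetate oxygen as a benzyl ether, ArCH2–O–C6. In one flask, the benzylic anion undergoes a [1,2]-Wittig shift that moves C6 from oxygen to C5 with retention, the alkoxide is acetylated, and PhI(OCOCF3)2 oxidises the silyloxy-dimethoxyphenyl ring so that C9a attacks its para carbon, giving the spirodienone. The step exploits the oxygen on C5 as a contractible tether and the para-oxygenated aryl ring as a latent cyclohexadienone.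

Key step: step 7

Remark: atom numbers follow the benzo[7]annulene skeleton of the target (C5 = CH–OAc, C6 and C7 = CHMe, C8 = CH2, C9 = spiro carbon, C9a = arene carbon bonded to C9). The target is the (5R,6S,7R) isomer. The key step is a single-flask sequence of three reagent additions without work-up between them.

Step 1
Reactants: 1 methyl (S)-3-hydroxybutanoate
Product: 2 methyl (2S,3S)-3-hydroxy-2-methylbutanoate
Conditions: LiN(iPr)2 (2.2 equiv), THF, −78 to −20 °C; then MeI, DMPU, −78 to 0 °C
Reagents that add atoms: iodomethane, CI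
Why: Fráter–Seebach alkylation: the chelated lithium alkoxide–enolate dianion should be methylated on the face opposite the C3 methyl group, which sets C2 anti to the hydroxyl (2S,3S); C3 comes from the starting material.

Step 2
Reactants: 2 methyl (2S,3S)-3-hydroxy-2-methylbutanoate; 3 3,4,5-trimethoxybenzyl bromide
Product: 4 methyl (2S,3S)-2-methyl-3-[(3,4,5-trimethoxybenzyl)oxy]butanoate
Conditions: Ag2O, CH2Cl2, 4 Å molecular sieves, rt, dark
Reagents that add atoms: none
Why: Silver-oxide-mediated Williamson etherification with a reactive benzylic bromide under non-basic conditions should avoid retro-aldol cleavage, elimination and epimerisation at C2; no stereocenter is touched.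

Step 3
Reactants: 4 methyl (2S,3S)-2-methyl-3-[(3,4,5-trimethoxybenzyl)oxy]butanoate
Product: 5 (2R,3S)-2-methyl-3-[(3,4,5-trimethoxybenzyl)oxy]butan-1-ol
Conditions: LiAlH4, THF, 0 °C
Reagents that add atoms: none
Why: Hydride reduction of the ester to the primary alcohol; the benzyl ether and both stereocenters are inert (the C2 descriptor changes by priority only).

Step 4
Reactants: 5 (2R,3S)-2-methyl-3-[(3,4,5-trimethoxybenzyl)oxy]butan-1-ol
Product: 6 5-({[(2S,3S)-4-iodo-3-methylbutan-2-yl]oxy}methyl)-1,2,3-trimethoxybenzene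
Conditions: I2, PPh3, imidazole, CH2Cl2, 0 °C to rt
Reagents that add atoms: iodine, II
Why: Appel-type iodination by displacement of the oxyphosphonium group at the primary CH2; neither stereocenter is a reacting centre.

Step 5
Reactants: 7 4-bromo-2,6-dimethoxyphenol
Product: 8 (4-bromo-2,6-dimethoxyphenoxy)(tert-butyl)dimethylsilane
Conditions: TBSCl, imidazole, DMF, rt
Reagents that add atoms: tert-butyldimethylsilyl chloride, CC(C)(C)[Si](C)(C)Cl
Why: Standard silylation of the phenol; the silyl ether should survive the organozinc and organolithium steps and is the group lost in the oxidative dearomatisation.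

Step 6
Reactants: 6 5-({[(2S,3S)-4-iodo-3-methylbutan-2-yl]oxy}methyl)-1,2,3-trimethoxybenzene; 8 (4-bromo-2,6-dimethoxyphenoxy)(tert-butyl)dimethylsilane
Product: 10 tert-butyl(2,6-dimethoxy-4-{(2R,3S)-2-methyl-3-[(3,4,5-trimethoxybenzyl)oxy]butyl}phenoxy)dimethylsilane, via alkylzinc iodide 9 (not isolated)
Conditions: Zn dust, I2 (cat.), DMA, 40 °C; then 8, Pd(OAc)2 (cat.), SPhos, THF, 50 °C
Reagents that add atoms: none
Why: Negishi coupling: zinc inserts into the primary C–I bond and the alkylzinc iodide couples with the aryl bromide at palladium, the bulky biarylphosphine favouring reductive elimination over β-hydride elimination; the two stereocenters are not involved.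

Step 7
Reactants: 10 tert-butyl(2,6-dimethoxy-4-{(2R,3S)-2-methyl-3-[(3,4,5-trimethoxybenzyl)oxy]butyl}phenoxy)dimethylsilane
Product: 13 (5R,6S,7R)-1,2,3,3',5'-pentamethoxy-6,7-dimethyl-4'-oxo-5,6,7,8-tetrahydrospiro[benzo[7]annulene-9,1'-cyclohexa[2,5]diene]-5-yl acetate, via lithium alkoxide 11 (not isolated), via benzylic acetate 12 (not isolated)
Conditions: s-BuLi, THF, −78 to −20 °C; Ac2O, −78 to 0 °C; then CF3CH2OH, PhI(OCOCF3)2, −40 °C
Reagents that add atoms: acetic anhydride, CC(=O)OC(C)=O
Why: s-BuLi deprotonates the benzylic CH2 next to the ether oxygen; the α-alkoxy carbanion cleaves to a caged ketyl/secondary-alkyl radical pair that recombines at carbon ([1,2]-Wittig rearrangement), so C6 migrates from oxygen to C5 with retention and the tether oxygen becomes the C5 alkoxide 11, which Ac2O traps as acetate 12. C5 is the only new stereocenter and is set in the recombination by 1,2-induction from C6: the solvated Li–O end of the ketyl should turn away from the branched C7 substituent, which favours the 5,6-syn (5R) isomer, probably only moderately. PhI(OCOCF3)2 in CF3CH2OH then oxidises the silyloxy-dimethoxyphenyl ring (hypervalent-iodine oxidation of O-silyl phenols) and C9a of the trimethoxyphenyl ring, activated by an ortho and a para methoxy group, attacks the para carbon of the oxidised ring in a 7-exo ipso Friedel–Crafts closure; loss of the silyl group gives the cross-conjugated dienone, as in phenolic oxidative spirocyclisations of diarylalkanes. The spiro carbon is not stereogenic and the two ortho carbons of the trimethoxyphenyl ring are equivalent, so that closure needs no facial or positional control. The step needs benzylic rather than ring lithiation and ipso attack faster than quinone methide formation; the oxygen-directed deprotonation, the acetate cap and the low temperature are meant to secure these.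

Compound list
1 | methyl (S)-3-hydroxybutanoate | C[C@H](O)CC(=O)OC | starting material
2 | methyl (2S,3S)-3-hydroxy-2-methylbutanoate | C[C@H](O)[C@H](C)C(=O)OC | intermediate
3 | 3,4,5-trimethoxybenzyl bromide (5-(bromomethyl)-1,2,3-trimethoxybenzene) | COc1cc(CBr)cc(OC)c1OC | starting material
4 | methyl (2S,3S)-2-methyl-3-[(3,4,5-trimethoxybenzyl)oxy]butanoate | C[C@H](OCc1cc(OC)c(OC)c(OC)c1)[C@H](C)C(=O)OC | intermediate
5 | (2R,3S)-2-methyl-3-[(3,4,5-trimethoxybenzyl)oxy]butan-1-ol | C[C@H](OCc1cc(OC)c(OC)c(OC)c1)[C@H](C)CO | intermediate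
6 | 5-({[(2S,3S)-4-iodo-3-methylbutan-2-yl]oxy}methyl)-1,2,3-trimethoxybenzene | C[C@H](OCc1cc(OC)c(OC)c(OC)c1)[C@H](C)CI | intermediate
7 | 4-bromo-2,6-dimethoxyphenol | COc1cc(Br)cc(OC)c1O | starting material
8 | (4-bromo-2,6-dimethoxyphenoxy)(tert-butyl)dimethylsilane | COc1cc(Br)cc(OC)c1O[Si](C)(C)C(C)(C)C | intermediate
9 | {(2S,3S)-2-methyl-3-[(3,4,5-trimethoxybenzyl)oxy]butyl}zinc iodide | C[C@H](OCc1cc(OC)c(OC)c(OC)c1)[C@H](C)C[Zn]I | intermediate
10 | tert-butyl(2,6-dimethoxy-4-{(2R,3S)-2-methyl-3-[(3,4,5-trimethoxybenzyl)oxy]butyl}phenoxy)dimethylsilane | COc1cc(C[C@@H](C)[C@H](C)OCc2cc(OC)c(OC)c(OC)c2)cc(OC)c1O[Si](C)(C)C(C)(C)C | intermediate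
11 | lithium (1R,2S,3R)-4-[4-(tert-butyldimethylsilyloxy)-3,5-dimethoxyphenyl]-2,3-dimethyl-1-(3,4,5-trimethoxyphenyl)butan-1-olate | [Li+].COc1cc(C[C@@H](C)[C@H](C)[C@@H]([O-])c2cc(OC)c(OC)c(OC)c2)cc(OC)c1O[Si](C)(C)C(C)(C)C | intermediate
12 | (1R,2S,3R)-4-[4-(tert-butyldimethylsilyloxy)-3,5-dimethoxyphenyl]-2,3-dimethyl-1-(3,4,5-trimethoxyphenyl)butyl acetate | COc1cc(C[C@@H](C)[C@H](C)[C@@H](OC(C)=O)c2cc(OC)c(OC)c(OC)c2)cc(OC)c1O[Si](C)(C)C(C)(C)C | intermediate
13 | (5R,6S,7R)-1,2,3,3',5'-pentamethoxy-6,7-dimethyl-4'-oxo-5,6,7,8-tetrahydrospiro[benzo[7]annulene-9,1'-cyclohexa[2,5]diene]-5-yl acetate | COC1=CC2(C=C(OC)C1=O)C[C@@H](C)[C@H](C)[C@@H](OC(C)=O)c1cc(OC)c(OC)c(OC)c12 | target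

Total step count: 7. Longest linear sequence: 6 steps (steps 1, 2, 3, 4, 6, 7); step 5 is a one-step side branch.

Steps most likely to fail

First, step 7. Ring lithiation next to a methoxy group or α′,β-elimination may compete with benzylic deprotonation. The radical pair may also recombine with poor facial selectivity at C5, and the oxidation has to run in the presence of the spent reagents of the first two stages. The fallback separates the three events and sets C5 with a reagent. It sets out from 10 and comes back to the route at 12. The [1,2]-Wittig rearrangement (s-BuLi, THF, then aqueous NH4Cl) is worked up to give the rearranged alcohol as a mixture of C1 epimers, (2S,3R)-4-[4-(tert-butyldimethylsilyloxy)-3,5-dimethoxyphenyl]-2,3-dimethyl-1-(3,4,5-trimethoxyphenyl)butan-1-ol F1. Dess–Martin oxidation under buffered, base-free conditions should give the aryl ketone (2S,3R)-4-[4-(tert-butyldimethylsilyloxy)-3,5-dimethoxyphenyl]-2,3-dimethyl-1-(3,4,5-trimethoxyphenyl)butan-1-one F2; the phenol ring is still aromatic at this stage, so no dienone competes. Corey–Bakshi–Shibata reduction with the methyl oxazaborolidine of the appropriate hand and BH3·SMe2 should then give the single (1R,2S,3R) alcohol F3 under catalyst control, with the aryl group as the larger substituent. Ac2O/pyridine gives 12, now isolated, and PhI(OCOCF3)2 in CF3CH2OH at −40 °C closes the ring to 13.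

Second, step 2. Alkylation of the hindered secondary hydroxyl may be slow, and the electron-rich bromide may hydrolyse or self-condense on silver oxide. The fallback replaces silver activation by acid-catalysed imidate alkylation; it sets out from 2 and comes back at 4. Commercial (3,4,5-trimethoxyphenyl)methanol is converted with Cl3CCN and catalytic DBU into (3,4,5-trimethoxyphenyl)methyl 2,2,2-trichloroacetimidate F4, which should etherify 2 under catalytic TfOH in CH2Cl2 at 0 °C to give 4.

Third, step 6. Zinc insertion into the β-branched iodide may be incomplete, or the alkylzinc may be protonated before it couples. The fallback reverses the polarity of the coupling; it sets out from 8 and comes back at 10. Mg turnings in THF convert 8 into the aryl Grignard reagent [4-(tert-butyldimethylsilyloxy)-3,5-dimethoxyphenyl]magnesium bromide F5, which is coupled with iodide 6 in an iron-catalysed Kumada-type reaction (Fe(acac)3, TMEDA, THF, 0 °C) to give 10.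

Further compounds
F1 | step 7 | (2S,3R)-4-[4-(tert-butyldimethylsilyloxy)-3,5-dimethoxyphenyl]-2,3-dimethyl-1-(3,4,5-trimethoxyphenyl)butan-1-ol, mixture of C1 epimers | COc1cc(C[C@@H](C)[C@H](C)C(O)c2cc(OC)c(OC)c(OC)c2)cc(OC)c1O[Si](C)(C)C(C)(C)C
F2 | step 7 | (2S,3R)-4-[4-(tert-butyldimethylsilyloxy)-3,5-dimethoxyphenyl]-2,3-dimethyl-1-(3,4,5-trimethoxyphenyl)butan-1-one | COc1cc(C[C@@H](C)[C@H](C)C(=O)c2cc(OC)c(OC)c(OC)c2)cc(OC)c1O[Si](C)(C)C(C)(C)C
F3 | step 7 | (1R,2S,3R)-4-[4-(tert-butyldimethylsilyloxy)-3,5-dimethoxyphenyl]-2,3-dimethyl-1-(3,4,5-trimethoxyphenyl)butan-1-ol | COc1cc(C[C@@H](C)[C@H](C)[C@@H](O)c2cc(OC)c(OC)c(OC)c2)cc(OC)c1O[Si](C)(C)C(C)(C)C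
F4 | step 2 | (3,4,5-trimethoxyphenyl)methyl 2,2,2-trichloroacetimidate | COc1cc(COC(=N)C(Cl)(Cl)Cl)cc(OC)c1OC
F5 | step 6 | [4-(tert-butyldimethylsilyloxy)-3,5-dimethoxyphenyl]magnesium bromide | COc1cc([Mg]Br)cc(OC)c1O[Si](C)(C)C(C)(C)C
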